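All runs stem from a simulated flask for an exercise, and the scatter is random.

How much product stands in this flask at 8.0 min, and which change raises it most?

| flask | solid substrate | coupling partner | initiator | remark | time |
|---|---|---|---|---|---|
| theta | 0.50 M | 2 M | 12 mM | run made earlier |  |
| delta | 0.50 M | 2 M | 50 mM | run made earlier |  |
| flask | 0.50 M | 2.00 M | 25 mM |  | 8.0 min |

| run | time / min | product / % | solid substrate / % |
|---|---|---|---|
| theta | 0.500 | 0 | 97.1 |
| theta | 0.833 | 0.7 | 95.3 |
| theta | 1.33 | 0.9 | 93.7 |
| theta | 2.50 | 2.5 | 88.4 |
| theta | 4.00 | 6.3 | 81.2 |
| theta | 6.00 | 11.1 | 72.3 |
| delta | 0.500 | 0.1 | 97.5 |
| delta | 0.833 | 1.3 | 96.0 |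
| delta | 1.33 | 1.6 | 93.1 |
| delta | 2.50 | 4.6 | 87.3 |
| delta | 4.00 | 10.7 | 80.4 |
| delta | 6.00 | 18.1 | 71.5 |

(scatter of a reading: 0.5 percentage points)

- amount of product at 8.0 min, in percent of the solid substrate charged
- the change that raises the amount of product at 8.0 min, in percent of the solid substrate charged most ("none" if none brings more than 2 percentage points) (east / north / north-east / none)
- amount of product at 8.0 min, in percent of the solid substrate charged, after north-east

- east: doubling the dissolution coefficient of the solid substrate, all else as stated
- north: doubling the solubility of the solid substrate, all else as stated
- north-east: doubling the amount of coupling partner, all else as stated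

- in percentages every species weighs as the solid substrate in it: one ended chains B counts as two
- as a solid, counted per litre of solution: solid substrate
- the numbers in the tables scatter by 0.5 percentage points (one standard deviation)
- steps thought possible: 2 second chain carrier -> ended chains A; 2 first chain carrier -> ended chains B; starting material + initiating radical -> capped initiator + first chain carrier; initiator -> 2 initiating radical; coupling partner + first chain carrier <-> product + second chain carrier; starting material + second chain carrier -> by-product + first chain carrier; solid substrate <-> starting material
- at the start none of the solid substrate is in solution

What do you balance first? The solid substrate, the limiting reagent, since its charge is smaller than the coupling partner's. Within the scatter, the charge is solid, dissolved starting material or product, so the pool in solution is one minus solid minus product.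

How fast does the pool fill? The solid left at 6.00 min reads 72.3% in theta and 71.5% in delta, so the feed, averaged over that time, reads 0.0468 /min of the charge.

How fast does it empty? From 4.00 min to 6.00 min, product rate over mean pool reads 0.165 /min in theta and 0.383 /min in delta.

Is that difference real? Yes: delta reads faster, by a factor of 2.32, against 2.04 for the root of the initiator ratio, which chains ended in pairs lead one to expect. Scaling both readings by that root to this flask gives 0.254 /min, the pool turnover: a pseudo-first-order constant, product made per minute per unit of pool.

And this flask? My reckoning: with the feed held steady and emptying at the turnover, its pool reckons to 16.0%, so product, as feed times time minus pool, reckons to 21.4%.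

Which change? If dissolving runs as coefficient times the gap between solubility and pool, doubling solubility subtracts the pool once, doubling the coefficient twice. With a pool above nil, I name north. The runs hold the coupling partner at one charge, so I read nothing for north-east and merely expect little.

The forecast gives 21%, east and 24.5%, holding that “East beats north because it keeps the driving force doubled”; on the change we differ.

This flask gives 21.7%. North adds most, 16 percentage points, more than east's 14 points or north-east's 0.73 points, which ends at 22.4%.

    2 second chain carrier → ended chains A (k = 7.00 × 10⁸ /M/s)
    2 first chain carrier → ended chains B (k = 4.60 × 10⁸ /M/s)
    starting material + initiating radical → capped initiator + first chain carrier (k = 8.10 × 10⁵ /M/s)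
    initiator → 2 initiating radical (k = 1.60 × 10⁻⁴ /s)
    coupling partner + first chain carrier ⇌ product + second chain carrier (K = 10.0, k = 4300 /M/s)
    starting material + second chain carrier → by-product + first chain carrier (k = 62000 /M/s)
    solid substrate ⇌ starting material, rate k7*(cs7 - [starting material]) while solid is left; crystals form when [starting material] > cs7 (solubility = 0.400 M, k = 0.00110 /s)

At 8.00 min this flask holds a pool of 15.0%, which at the turnover reckons to a product rate of 0.0381 /min. The neighbour charged with 1.2 M of solid substrate holds 6.56 × 10⁻⁸ M of second chain carrier, as this flask does; I carry the turnover over unchanged and, taking equal moles to dissolve, set its feed at 0.0195 /min of its charge. That reckons to 8.93% product, and the neighbour gave 9.05%.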